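**Retrosynthetic overview**

1. The 11,12-dial comes last, by double oxidation of an 11,12-diol, and the C1 ester by acylation of a 1β-alcohol. The 5α-hydroxyl comes from α-epoxidation of C5=C6 in a 5,7-dienolide and reductive opening at C6.
2. Key disconnection: the C9–C10 bond of ring B, formed by light-driven conrotatory 6π closure of the seco-B triene C10=C5–C6=C7(Z)–C8=C9, in which C8=C9 is the double bond of a butenolide with its carbonyl at C11.
3. Feature the strategy rests on: in ring B, H-9 is anti to the C10 methyl across C9–C10, C11 and C12 sit cis on the C8–C9 edge (so they can be tied as a butenolide), and the C1 oxygen is next to C10, where it can choose the face of closure.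
4. The triene comes from a ring-A enyne and 4-bromofuran-2(5H)-one (Sonogashira coupling for C7–C8, then Z-semihydrogenation). The enyne comes from 2-methylcyclohexane-1,3-dione (enol ether, two methylations, acetylide addition with transposition, CBS reduction for C1).
5. Ring order: ring A and the butenolide are bought, ring B closes last (step 10), and the lactone ring is opened at the end.

Key step: step 10

Remark: drimane numbering is used throughout, also for the monocyclic precursors (C1 = oxygen-bearing ring-A carbon, C10 = methyl-bearing carbon, C11 on C9, C12 on C8); TBS = tert-butyldimethylsilyl; the (S)-oxazaborolidine is assumed to give the (R)-carbinol by the usual large/small model with the tetrasubstituted alkene as the large group.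

**Route**

Step 1
Reactants: 1 2-methylcyclohexane-1,3-dione
Product: 2 3-isobutoxy-2-methylcyclohex-2-en-1-one
Conditions: i-BuOH, p-toluenesulfonic acid monohydrate (cat.), toluene, reflux, Dean–Stark
Reagents that add atoms: isobutanol CC(C)CO
Why: Acid-catalysed condensation of the symmetrical 1,3-dione with the alcohol (vinylogous esterification, water removed azeotropically) should give a single enol ether.

Step 2
Reactants: 2 3-isobutoxy-2-methylcyclohex-2-en-1-one
Product: 4 3-isobutoxy-2,6-dimethylcyclohex-2-en-1-one (racemic), via lithium enolate 3 (not isolated)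
Conditions: LiN(iPr)2, THF, −78 °C; MeI, −78 → 0 °C
Reagents that add atoms: iodomethane CI
Why: Stork–Danheiser kinetic deprotonation of the vinylogous ester at the α′ carbon followed by SN2 methylation should install the first methyl; the stereocentre formed is racemic and is erased in step 3.

Step 3
Reactants: 4 3-isobutoxy-2,6-dimethylcyclohex-2-en-1-one
Product: 6 3-isobutoxy-2,6,6-trimethylcyclohex-2-en-1-one, via lithium enolate 5 (not isolated)
Conditions: LiN(iPr)2, THF, −78 °C; MeI, DMPU, −78 °C → rt
Reagents that add atoms: iodomethane CI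
Why: A second kinetic α′ enolisation–methylation (Stork–Danheiser alkylation) at the only remaining α′ hydrogen should complete the gem-dimethyl carbon that becomes C4.

Step 4
Reactants: 6 3-isobutoxy-2,6,6-trimethylcyclohex-2-en-1-one; 7 ethynyltrimethylsilane
Product: 10 2,4,4-trimethyl-3-[(trimethylsilyl)ethynyl]cyclohex-2-en-1-one, via lithium acetylide 8 (not isolated), via tertiary carbinol 9 (not isolated)
Conditions: 7, n-BuLi, THF, −78 °C; add 6, −78 °C → rt; then 2 M HCl, THF, rt
Reagents that add atoms: none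
Why: Stork–Danheiser transposition, in which the slim lithium acetylide adds 1,2 to the hindered vinylogous-ester carbonyl and aqueous acid then hydrolyses the enol ether with loss of water, should place the alkyne on the carbon next to the gem-dimethyl group (future C5) and the ketone at future C1.

Step 5
Reactants: 10 2,4,4-trimethyl-3-[(trimethylsilyl)ethynyl]cyclohex-2-en-1-one
Product: 11 (R)-2,4,4-trimethyl-3-[(trimethylsilyl)ethynyl]cyclohex-2-en-1-ol
Conditions: (S)-1-methyl-3,3-diphenyltetrahydro-1H,3H-pyrrolo[1,2-c][1,3,2]oxazaborole (10 mol %), catecholborane, toluene, −78 °C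
Reagents that add atoms: none
Why: Corey–Bakshi–Shibata reduction, in which the tetrasubstituted alkene arm acts as the large and the ring CH2 as the small substituent, should deliver hydride to the face that gives the (R)-carbinol (C1, the future 1β oxygen), while catecholborane at low temperature leaves the silylalkyne untouched.

Step 6
Reactants: 11 (R)-2,4,4-trimethyl-3-[(trimethylsilyl)ethynyl]cyclohex-2-en-1-ol
Product: 12 (R)-tert-butyldimethyl({2,4,4-trimethyl-3-[(trimethylsilyl)ethynyl]cyclohex-2-en-1-yl}oxy)silane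
Conditions: TBSCl, imidazole, DMF, rt
Reagents that add atoms: tert-butyldimethylsilyl chloride CC(C)(C)[Si](C)(C)Cl
Why: Imidazole-promoted silylation of the secondary allylic alcohol (silyl ether formation) proceeds without change at C1 and installs the bulky group later used for facial control.

Step 7
Reactants: 12 (R)-tert-butyldimethyl({2,4,4-trimethyl-3-[(trimethylsilyl)ethynyl]cyclohex-2-en-1-yl}oxy)silane
Product: 13 (R)-tert-butyl[(3-ethynyl-2,4,4-trimethylcyclohex-2-en-1-yl)oxy]dimethylsilane
Conditions: K2CO3 (cat.), MeOH, rt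
Reagents that add atoms: none
Why: Base-catalysed methanolysis of the alkynyl C–Si bond (protodesilylation) is selective for the trimethylsilyl alkyne over the TBS ether.

Step 8
Reactants: 13 (R)-tert-butyl[(3-ethynyl-2,4,4-trimethylcyclohex-2-en-1-yl)oxy]dimethylsilane; 14 4-bromofuran-2(5H)-one
Product: 15 4-{[(3R)-3-(tert-butyldimethylsilyloxy)-2,6,6-trimethylcyclohex-1-en-1-yl]ethynyl}furan-2(5H)-one
Conditions: PdCl2(PPh3)2 (5 mol %), CuI (10 mol %), i-Pr2NEt, THF, rt
Reagents that add atoms: none
Why: Sonogashira coupling should form the C7–C8 bond under mild conditions, because the β-bromobutenolide is a vinylogous acyl bromide that undergoes oxidative addition readily and the hindered amine does not add to it.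

Step 9
Reactants: 15 4-{[(3R)-3-(tert-butyldimethylsilyloxy)-2,6,6-trimethylcyclohex-1-en-1-yl]ethynyl}furan-2(5H)-one
Product: 16 4-{(Z)-2-[(3R)-3-(tert-butyldimethylsilyloxy)-2,6,6-trimethylcyclohex-1-en-1-yl]ethenyl}furan-2(5H)-one
Conditions: H2 (1 atm), Pd/CaCO3 poisoned with Pb(OAc)2, quinoline, EtOAc/hexane, 0 °C, dark; used at once
Reagents that add atoms: none
Why: Lindlar semihydrogenation delivers both hydrogens syn on the catalyst surface to give the Z C6=C7 alkene, as in dienyne-to-previtamin D reductions, and cold, dark handling is meant to prevent the [1,7]-hydrogen shift and dark disrotatory closure of the labile triene.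

Step 10
Reactants: 16 4-{(Z)-2-[(3R)-3-(tert-butyldimethylsilyloxy)-2,6,6-trimethylcyclohex-1-en-1-yl]ethenyl}furan-2(5H)-one
Product: 17 1β-(tert-butyldimethylsilyloxy)-12-hydroxydrima-5,7-dien-11-oic acid lactone (carbonyl at C11; 9α-H; 10β-methyl)
Conditions: hν (365 nm), degassed Et2O (0.005 M), −30 °C; solvent removed cold
Reagents that add atoms: none
Why: Light excites the linear trienoate C10=C5–C6=C7–C8=C9–C11=O in its helical cZc conformer, and the termini C10 and C9 bond antarafacially in a conrotatory 6π electrocyclisation, the reaction type by which previtamin D closes to provitamin D and lumisterol at the same methyl-bearing ring-A carbon. Ring B is thereby closed as a six-membered carbocycle in a pericyclic (electrocyclic, conrotatory) mode, with the double bonds shifted to C5=C6 and C7=C8. C9 is controlled by orbital symmetry: the butenolide holds H-9 inside and C11 outside on C8=C9, ring A holds the methyl inside on C10=C5, and conrotation turns the two inside groups to opposite faces, so H-9 ends up anti to the C10 methyl. C10 is controlled by the C1 stereocentre: the silyloxy group sits pseudoaxial to escape A(1,2) strain with the C10 methyl and covers the β face of C10, so the helix in which C9 reaches C10 from the α face should be preferred and the methyl is pushed β, cis to the C1 oxygen, while the C4 methyls lie on the far side of C5 and mainly meet H-6. The step needs the anti (photochemical) and not the syn (thermal) mode, one helical sense, and a one-way conversion: the low temperature suppresses dark disrotatory closure and the [1,7]-hydrogen shift from the C10 methyl, any E isomer formed at C6=C7 absorbs the same light and is returned to Z, and the product diene, cut off from the carbonyl by sp3 C9, is expected to be nearly transparent at 365 nm so that reopening stays minor.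

Step 11
Reactants: 17 1β-(tert-butyldimethylsilyloxy)-12-hydroxydrima-5,7-dien-11-oic acid lactone
Product: 18 1β-(tert-butyldimethylsilyloxy)drima-5,7-diene-11,12-diol (9α-H)
Conditions: i-Bu2AlH (4 equiv), CH2Cl2, −78 → −20 °C; aqueous KNaC4H4O6 work-up
Reagents that add atoms: none
Why: Hydride reduction of the lactone to the 11,12-diol with a Lewis-acidic, non-basic aluminium hydride at low temperature should outpace removal of the acidic, allylic α-hydrogen at C9, so the C9 configuration and the diene position survive.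

Step 12
Reactants: 18 1β-(tert-butyldimethylsilyloxy)drima-5,7-diene-11,12-diol
Product: 21 1β-(tert-butyldimethylsilyloxy)-11-hydroxydrima-5,7-dien-12-oic acid lactone (carbonyl at C12), via hydroxy dienal 19 (not isolated), via lactol 20 (not isolated)
Conditions: activated MnO2 (excess), CH2Cl2, rt
Reagents that add atoms: none
Why: Chemoselective allylic oxidation with oxidative lactonisation: MnO2 oxidises only the allylic C12 alcohol, the aldehyde is captured by the C11 hydroxyl as a five-membered lactol, and this allylic carbinol is oxidised further, so the carbonyl is transposed to C12 and conjugated with the 5,7-diene.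

Step 13
Reactants: 21 1β-(tert-butyldimethylsilyloxy)-11-hydroxydrima-5,7-dien-12-oic acid lactone
Product: 22 1β-(tert-butyldimethylsilyloxy)-5α,6α-epoxy-11-hydroxydrim-7-en-12-oic acid lactone
Conditions: mCPBA, NaHCO3, CH2Cl2, 0 °C
Reagents that add atoms: 3-chloroperoxybenzoic acid O=C(OO)c1cccc(Cl)c1
Why: Prilezhaev epoxidation should be chemoselective for the electron-rich, distal C5=C6 bond of the dienoate and occur on the α face, anti to the axial C10 methyl and the 4β methyl, which sets the C5 oxygen α.

Step 14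
Reactants: 22 1β-(tert-butyldimethylsilyloxy)-5α,6α-epoxy-11-hydroxydrim-7-en-12-oic acid lactone
Product: 23 1β-(tert-butyldimethylsilyloxy)-5α,11-dihydroxydrim-7-en-12-oic acid lactone (lactone to O-11)
Conditions: Pd2(dba)3·CHCl3 (2.5 mol %), PBu3 (10 mol %), HCO2H, Et3N, dioxane, rt
Reagents that add atoms: none
Why: Tsuji–Shimizu-type hydrogenolysis of an alkenyl oxirane, in which zerovalent palladium ionises the allylic C6–O bond to a π-allyl complex carrying the C5 alkoxide and formate-derived hydride is transferred to C6 as established for γ,δ-epoxy-α,β-unsaturated esters, should give the homoallylic tertiary alcohol with C7=C8 left conjugated and the 5α C–O bond untouched.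

Step 15
Reactants: 23 1β-(tert-butyldimethylsilyloxy)-5α,11-dihydroxydrim-7-en-12-oic acid lactone
Product: 24 1β-(tert-butyldimethylsilyloxy)drim-7-ene-5α,11,12-triol
Conditions: LiAlH4, THF, 0 °C
Reagents that add atoms: none
Why: 1,2-Reduction of the α,β-unsaturated lactone by LiAlH4 gives the allylic 11,12-diol, and the C9 hydrogen, which is not activated by the carbonyl here, is not at risk.

Step 16
Reactants: 24 1β-(tert-butyldimethylsilyloxy)drim-7-ene-5α,11,12-triol
Product: 25 1β-(tert-butyldimethylsilyloxy)-11,12-O-isopropylidenedrim-7-ene-5α,11,12-triol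
Conditions: Me2C(OMe)2, pyridinium p-toluenesulfonate (cat.), CH2Cl2, rt
Reagents that add atoms: 2,2-dimethoxypropane COC(C)(C)OC
Why: Acid-catalysed transketalisation links the two primary hydroxyls, held cis on the C8–C9 edge, as a seven-membered isopropylidene acetal (as with cis-but-2-ene-1,4-diols), while the tertiary C5 hydroxyl and the silyl ether do not react under this mild acid.

Step 17
Reactants: 25 1β-(tert-butyldimethylsilyloxy)-11,12-O-isopropylidenedrim-7-ene-5α,11,12-triol
Product: 26 11,12-O-isopropylidenedrim-7-ene-1β,5α,11,12-tetraol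
Conditions: Bu4NF, THF, 45 °C
Reagents that add atoms: none
Why: Fluoride-induced desilylation cleaves the hindered secondary silyl ether, the acetal and the tertiary alcohol being inert to fluoride.

Step 18
Reactants: 27 (E)-p-coumaric acid
Product: 29 (E)-4-(tert-butyldimethylsilyloxy)cinnamic acid, via bis-silyl ester 28 (not isolated)
Conditions: TBSCl (2.5 equiv), imidazole, DMF, rt; then AcOH/THF/H2O, rt
Reagents that add atoms: tert-butyldimethylsilyl chloride CC(C)(C)[Si](C)(C)Cl
Why: Exhaustive silylation followed by selective hydrolysis of the much more labile silyl ester, aryl silyl ethers being stable to mild aqueous acid, should give the phenol-protected acid with the E alkene unchanged.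

Step 19
Reactants: 26 11,12-O-isopropylidenedrim-7-ene-1β,5α,11,12-tetraol; 29 (E)-4-(tert-butyldimethylsilyloxy)cinnamic acid
Product: 31 1β-O-[(E)-4-(tert-butyldimethylsilyloxy)cinnamoyl]-11,12-O-isopropylidenedrim-7-ene-1β,5α,11,12-tetraol, via mixed anhydride 30 (not isolated)
Conditions: 29, 2,4,6-trichlorobenzoyl chloride, Et3N, THF, rt; then 26, 4-(dimethylamino)pyridine, toluene, 60 °C
Reagents that add atoms: none
Why: Yamaguchi esterification, in which 4-(dimethylamino)pyridine attacks the unhindered cinnamoyl carbonyl of the mixed anhydride and the acylpyridinium acylates the equatorial secondary 1β hydroxyl, should leave the far more hindered tertiary 5α hydroxyl alone.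

Step 20
Reactants: 31 1β-O-[(E)-4-(tert-butyldimethylsilyloxy)cinnamoyl]-11,12-O-isopropylidenedrim-7-ene-1β,5α,11,12-tetraol
Product: 32 1β-O-[(E)-4-(tert-butyldimethylsilyloxy)cinnamoyl]drim-7-ene-1β,5α,11,12-tetraol
Conditions: pyridinium p-toluenesulfonate (cat.), MeOH, rt
Reagents that add atoms: none
Why: Mild acid-catalysed methanolysis (transketalisation) removes the strained seven-membered acetal under conditions that leave the aryl silyl ether, the cinnamate and the tertiary alcohol alone.

Step 21
Reactants: 32 1β-O-[(E)-4-(tert-butyldimethylsilyloxy)cinnamoyl]drim-7-ene-1β,5α,11,12-tetraol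
Product: 34 1β-[(E)-4-(tert-butyldimethylsilyloxy)cinnamoyloxy]-5α-hydroxydrim-7-ene-11,12-dial (9α-H), via bis-alkoxysulfonium salt 33 (not isolated)
Conditions: (COCl)2, DMSO, CH2Cl2, −78 °C; Et3N, −78 → −40 °C; pH 7 buffer quench
Reagents that add atoms: none
Why: Swern oxidation converts both primary alcohols to aldehydes through alkoxysulfonium ylides without over-oxidation, and keeping the amine stage cold with a neutral quench should avoid epimerisation at C9, as for polygodial-type ene-dials.

Step 22
Reactants: 34 1β-[(E)-4-(tert-butyldimethylsilyloxy)cinnamoyloxy]-5α-hydroxydrim-7-ene-11,12-dial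
Product: 35 CNP0323926.1, 1β-[(E)-4-hydroxycinnamoyloxy]-5α-hydroxydrim-7-ene-11,12-dial ((1R,5R,9R,10S) in drimane numbering)
Conditions: Bu4NF, AcOH (1:1), THF, 0 °C
Reagents that add atoms: none
Why: Buffered fluoride desilylation cleaves the aryl silyl ether very rapidly, and the acetic acid keeps the medium from epimerising C9 or eliminating the C5 hydroxyl.

**Compound list**

1 | 2-methylcyclohexane-1,3-dione | CC1C(=O)CCCC1=O | starting material
2 | 3-isobutoxy-2-methylcyclohex-2-en-1-one | CC1=C(OCC(C)C)CCCC1=O | intermediate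
3 | lithium 5-isobutoxy-6-methylcyclohexa-1,5-dien-1-olate | [Li]OC1=CCCC(OCC(C)C)=C1C | intermediate
4 | 3-isobutoxy-2,6-dimethylcyclohex-2-en-1-one (racemic) | CC1CCC(OCC(C)C)=C(C)C1=O | intermediate
5 | lithium 5-isobutoxy-2,6-dimethylcyclohexa-1,5-dien-1-olate | [Li]OC1=C(C)CCC(OCC(C)C)=C1C | intermediate
6 | 3-isobutoxy-2,6,6-trimethylcyclohex-2-en-1-one | CC1(C)CCC(OCC(C)C)=C(C)C1=O | intermediate
7 | ethynyltrimethylsilane | C#C[Si](C)(C)C | starting material
8 | lithium (trimethylsilyl)acetylide | [Li]C#C[Si](C)(C)C | intermediate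
9 | 3-isobutoxy-2,6,6-trimethyl-1-[(trimethylsilyl)ethynyl]cyclohex-2-en-1-ol (racemic) | CC1(C)CCC(OCC(C)C)=C(C)C1(O)C#C[Si](C)(C)C | intermediate
10 | 2,4,4-trimethyl-3-[(trimethylsilyl)ethynyl]cyclohex-2-en-1-one | CC1(C)CCC(=O)C(C)=C1C#C[Si](C)(C)C | intermediate
11 | (R)-2,4,4-trimethyl-3-[(trimethylsilyl)ethynyl]cyclohex-2-en-1-ol | CC1(C)CC[C@@H](O)C(C)=C1C#C[Si](C)(C)C | intermediate
12 | (R)-tert-butyldimethyl({2,4,4-trimethyl-3-[(trimethylsilyl)ethynyl]cyclohex-2-en-1-yl}oxy)silane | CC1(C)CC[C@@H](O[Si](C)(C)C(C)(C)C)C(C)=C1C#C[Si](C)(C)C | intermediate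
13 | (R)-tert-butyl[(3-ethynyl-2,4,4-trimethylcyclohex-2-en-1-yl)oxy]dimethylsilane | CC1(C)CC[C@@H](O[Si](C)(C)C(C)(C)C)C(C)=C1C#C | intermediate
14 | 4-bromofuran-2(5H)-one | O=C1C=C(Br)CO1 | starting material
15 | 4-{[(3R)-3-(tert-butyldimethylsilyloxy)-2,6,6-trimethylcyclohex-1-en-1-yl]ethynyl}furan-2(5H)-one | CC1(C)CC[C@@H](O[Si](C)(C)C(C)(C)C)C(C)=C1C#CC1=CC(=O)OC1 | intermediate
16 | 4-{(Z)-2-[(3R)-3-(tert-butyldimethylsilyloxy)-2,6,6-trimethylcyclohex-1-en-1-yl]ethenyl}furan-2(5H)-one | CC1(C)CC[C@@H](O[Si](C)(C)C(C)(C)C)C(C)=C1/C=C\C1=CC(=O)OC1 | intermediate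
17 | 1β-(tert-butyldimethylsilyloxy)-12-hydroxydrima-5,7-dien-11-oic acid lactone (carbonyl at C11; 9α-H; 10β-methyl) | CC1(C)CC[C@@H](O[Si](C)(C)C(C)(C)C)[C@]2(C)[C@H]3C(=O)OCC3=CC=C12 | intermediate
18 | 1β-(tert-butyldimethylsilyloxy)drima-5,7-diene-11,12-diol | CC1(C)CC[C@@H](O[Si](C)(C)C(C)(C)C)[C@]2(C)[C@@H](CO)C(CO)=CC=C12 | intermediate
19 | 1β-(tert-butyldimethylsilyloxy)-11-hydroxydrima-5,7-dien-12-al | CC1(C)CC[C@@H](O[Si](C)(C)C(C)(C)C)[C@]2(C)[C@@H](CO)C(C=O)=CC=C12 | intermediate
20 | 1β-(tert-butyldimethylsilyloxy)-11,12-epoxydrima-5,7-dien-12-ol (lactol; C12 epimers) | CC1(C)CC[C@@H](O[Si](C)(C)C(C)(C)C)[C@]2(C)[C@H]3COC(O)C3=CC=C12 | intermediate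
21 | 1β-(tert-butyldimethylsilyloxy)-11-hydroxydrima-5,7-dien-12-oic acid lactone (carbonyl at C12) | CC1(C)CC[C@@H](O[Si](C)(C)C(C)(C)C)[C@]2(C)[C@H]3COC(=O)C3=CC=C12 | intermediate
22 | 1β-(tert-butyldimethylsilyloxy)-5α,6α-epoxy-11-hydroxydrim-7-en-12-oic acid lactone | CC1(C)CC[C@@H](O[Si](C)(C)C(C)(C)C)[C@]2(C)[C@H]3COC(=O)C3=C[C@@H]4O[C@]124 | intermediate
23 | 1β-(tert-butyldimethylsilyloxy)-5α,11-dihydroxydrim-7-en-12-oic acid lactone (lactone to O-11) | CC1(C)CC[C@@H](O[Si](C)(C)C(C)(C)C)[C@]2(C)[C@H]3COC(=O)C3=CC[C@@]12O | intermediate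
24 | 1β-(tert-butyldimethylsilyloxy)drim-7-ene-5α,11,12-triol | CC1(C)CC[C@@H](O[Si](C)(C)C(C)(C)C)[C@]2(C)[C@@H](CO)C(CO)=CC[C@@]12O | intermediate
25 | 1β-(tert-butyldimethylsilyloxy)-11,12-O-isopropylidenedrim-7-ene-5α,11,12-triol | CC1(C)CC[C@@H](O[Si](C)(C)C(C)(C)C)[C@]2(C)[C@H]3COC(C)(C)OCC3=CC[C@@]12O | intermediate
26 | 11,12-O-isopropylidenedrim-7-ene-1β,5α,11,12-tetraol | CC1(C)CC[C@@H](O)[C@]2(C)[C@H]3COC(C)(C)OCC3=CC[C@@]12O | intermediate
27 | (E)-p-coumaric acid | O=C(O)/C=C/c1ccc(O)cc1 | starting material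
28 | tert-butyldimethylsilyl (E)-4-(tert-butyldimethylsilyloxy)cinnamate | CC(C)(C)[Si](C)(C)OC(=O)/C=C/c1ccc(O[Si](C)(C)C(C)(C)C)cc1 | intermediate
29 | (E)-4-(tert-butyldimethylsilyloxy)cinnamic acid | O=C(O)/C=C/c1ccc(O[Si](C)(C)C(C)(C)C)cc1 | intermediate
30 | (E)-4-(tert-butyldimethylsilyloxy)cinnamic 2,4,6-trichlorobenzoic anhydride | O=C(OC(=O)c1c(Cl)cc(Cl)cc1Cl)/C=C/c1ccc(O[Si](C)(C)C(C)(C)C)cc1 | intermediate
31 | 1β-O-[(E)-4-(tert-butyldimethylsilyloxy)cinnamoyl]-11,12-O-isopropylidenedrim-7-ene-1β,5α,11,12-tetraol | CC1(C)CC[C@@H](OC(=O)/C=C/c2ccc(O[Si](C)(C)C(C)(C)C)cc2)[C@]2(C)[C@H]3COC(C)(C)OCC3=CC[C@@]12O | intermediate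
32 | 1β-O-[(E)-4-(tert-butyldimethylsilyloxy)cinnamoyl]drim-7-ene-1β,5α,11,12-tetraol | CC1(C)CC[C@@H](OC(=O)/C=C/c2ccc(O[Si](C)(C)C(C)(C)C)cc2)[C@]2(C)[C@@H](CO)C(CO)=CC[C@@]12O | intermediate
33 | 11,12-bis(dimethylsulfonio-oxy) derivative of 32, dichloride | CC1(C)CC[C@@H](OC(=O)/C=C/c2ccc(O[Si](C)(C)C(C)(C)C)cc2)[C@]2(C)[C@@H](CO[S+](C)C)C(CO[S+](C)C)=CC[C@@]12O.[Cl-].[Cl-] | intermediate
34 | 1β-[(E)-4-(tert-butyldimethylsilyloxy)cinnamoyloxy]-5α-hydroxydrim-7-ene-11,12-dial | CC1(C)CC[C@@H](OC(=O)/C=C/c2ccc(O[Si](C)(C)C(C)(C)C)cc2)[C@]2(C)[C@@H](C=O)C(C=O)=CC[C@@]12O | intermediate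
35 | CNP0323926.1, 1β-[(E)-4-hydroxycinnamoyloxy]-5α-hydroxydrim-7-ene-11,12-dial | CC1(C)CC[C@@H](OC(=O)/C=C/c2ccc(O)cc2)[C@]2(C)[C@@H](C=O)C(C=O)=CC[C@@]12O | target

**Step count**

Total: 22 steps. Longest linear sequence: 21 steps (steps 1–17 and 19–22; step 18 is the side branch).

**Steps most likely to fail**

Step 10. The twist that the C4 gem-dimethyl group forces on the C5–C6 bond may depopulate the closing conformer, so that the excited triene relaxes mainly by Z/E isomerisation or hydrogen shift, or closure may occur in the unwanted helical sense. The fallback closes ring B thermally by a Diels–Alder reaction; it sets out from alkyne 13 and comes back at triol 24.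
- Semihydrogenation of 13 (H2, Pd/CaCO3 poisoned with Pb(OAc)2, quinoline) would give the diene (R)-tert-butyldimethyl[(2,4,4-trimethyl-3-vinylcyclohex-2-en-1-yl)oxy]silane F1.
- Heating F1 with dimethyl acetylenedicarboxylate (neat, 110 °C) would form the C9–C10 and C7–C8 bonds, the dienophile reaching C10 anti to the pseudoaxial silyloxy group, to give dimethyl 1β-(tert-butyldimethylsilyloxy)drima-5,8-diene-11,12-dioate F2.
- mCPBA should epoxidise the electron-rich C5=C6 from the α face to give the 5α,6α-epoxide F3.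
- DBU should open F3 by deprotonation at C7 and vinylogous β-elimination to give dimethyl 1β-(tert-butyldimethylsilyloxy)-5α-hydroxydrima-6,8-diene-11,12-dioate F4.
- Hydrogenation of the disubstituted C6=C7 (H2, Pd/C, EtOAc) would give dimethyl 1β-(tert-butyldimethylsilyloxy)-5α-hydroxydrim-8-ene-11,12-dioate F5.
- Deprotonation at C7 with LiN(iPr)2 and kinetic protonation at C9 anti to the C10 methyl (AcOH, −78 °C) would give dimethyl 1β-(tert-butyldimethylsilyloxy)-5α-hydroxydrim-7-ene-11,12-dioate (9α-H) F6.
- LiAlH4 reduction of F6 would give 24.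

Step 9. Hydrogenation may stall at, or over-reduce, the hindered doubly conjugated alkyne, and the Z-triene may drift thermally (hydrogen shift, dark closure) during a slow reduction. The fallback makes the Z alkene before the C7–C8 bond; it sets out from alkyne 13 and bromide 14 and comes back at triene 16.
- 13 would be iodinated (N-iodosuccinimide, AgNO3 cat., acetone) to (R)-tert-butyl{[3-(iodoethynyl)-2,4,4-trimethylcyclohex-2-en-1-yl]oxy}dimethylsilane F7.
- Diimide reduction of F7 (2-nitrobenzenesulfonyl hydrazide, Et3N) would give the (Z)-2-iodoethenyl compound F8.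
- 14 would be stannylated (Bu3SnSnBu3, Pd(PPh3)4, toluene) to 4-(tributylstannyl)furan-2(5H)-one F9.
- Stille coupling of F8 with F9 (Pd(PPh3)4, CuI, DMF, at or below rt, dark) should proceed with retention of alkene geometry and give 16.

Step 14. Ionisation on the β face, syn to the axial C10 methyl, may be slow, or hydride may be delivered to the wrong end of the allyl unit. The fallback opens the epoxide by electron transfer; it sets out from epoxide 22 and comes back at hydroxy lactone 23.
- SmI2 (THF/MeOH, −78 °C) should reduce the enoate, cleave the C6–O bond and, after α-protonation, give the deconjugated 1β-(tert-butyldimethylsilyloxy)-5α,11-dihydroxydrim-6-en-12-oic acid lactone F10.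
- DBU (CH2Cl2, rt) would move the double bond back into conjugation to give 23.

**Further compounds**

F1 | step 10 | (R)-tert-butyldimethyl[(2,4,4-trimethyl-3-vinylcyclohex-2-en-1-yl)oxy]silane | CC1(C)CC[C@@H](O[Si](C)(C)C(C)(C)C)C(C)=C1C=C
F2 | step 10 | dimethyl 1β-(tert-butyldimethylsilyloxy)drima-5,8-diene-11,12-dioate | CC1(C)CC[C@@H](O[Si](C)(C)C(C)(C)C)[C@]2(C)C(C(=O)OC)=C(C(=O)OC)CC=C12
F3 | step 10 | dimethyl 1β-(tert-butyldimethylsilyloxy)-5α,6α-epoxydrim-8-ene-11,12-dioate | CC1(C)CC[C@@H](O[Si](C)(C)C(C)(C)C)[C@]2(C)C(C(=O)OC)=C(C(=O)OC)C[C@@H]3O[C@]123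
F4 | step 10 | dimethyl 1β-(tert-butyldimethylsilyloxy)-5α-hydroxydrima-6,8-diene-11,12-dioate | CC1(C)CC[C@@H](O[Si](C)(C)C(C)(C)C)[C@]2(C)C(C(=O)OC)=C(C(=O)OC)C=C[C@@]12O
F5 | step 10 | dimethyl 1β-(tert-butyldimethylsilyloxy)-5α-hydroxydrim-8-ene-11,12-dioate | CC1(C)CC[C@@H](O[Si](C)(C)C(C)(C)C)[C@]2(C)C(C(=O)OC)=C(C(=O)OC)CC[C@@]12O
F6 | step 10 | dimethyl 1β-(tert-butyldimethylsilyloxy)-5α-hydroxydrim-7-ene-11,12-dioate (9α-H) | CC1(C)CC[C@@H](O[Si](C)(C)C(C)(C)C)[C@]2(C)[C@@H](C(=O)OC)C(C(=O)OC)=CC[C@@]12O
F7 | step 9 | (R)-tert-butyl{[3-(iodoethynyl)-2,4,4-trimethylcyclohex-2-en-1-yl]oxy}dimethylsilane | CC1(C)CC[C@@H](O[Si](C)(C)C(C)(C)C)C(C)=C1C#CI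
F8 | step 9 | (R)-tert-butyl({3-[(Z)-2-iodoethenyl]-2,4,4-trimethylcyclohex-2-en-1-yl}oxy)dimethylsilane | CC1(C)CC[C@@H](O[Si](C)(C)C(C)(C)C)C(C)=C1/C=C\I
F9 | step 9 | 4-(tributylstannyl)furan-2(5H)-one | O=C1C=C([Sn](CCCC)(CCCC)CCCC)CO1
F10 | step 14 | 1β-(tert-butyldimethylsilyloxy)-5α,11-dihydroxydrim-6-en-12-oic acid lactone (C8 epimers) | CC1(C)CC[C@@H](O[Si](C)(C)C(C)(C)C)[C@]2(C)[C@H]3COC(=O)C3C=C[C@@]12O
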